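If a solid keeps its solution at one steady concentration, it falls by equal steps in equal times whatever the charge, and that was the rule I looked for in these flasks, where solid Q gives the ring D.

| flask | Q | temperature | remark | time |
|---|---|---|---|---|
| oak | 0.20 M | 80 °C | run made earlier |  |
| Saturday's | 0.10 M | 80 °C |  | 8.0 min |
| Monday's | 0.10 M | 65 °C |  | 8.0 min |
| Thursday's | 0.10 M | 50 °C |  | 8.0 min |
| Sunday's | 0.10 M | 95 °C |  | 8.0 min |

oak run (percent of the Q charged)

| time / s | D / % | Q / % |
|---|---|---|
| 10.0 | 1.2 | 87.9 |
| 12.0 | 0 | 86.4 |
| 20.0 | 1.7 | 78.4 |
| 40.0 | 5.2 | 64.2 |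
| 60.0 | 7.3 | 50.1 |
| 90.0 | 10.2 | 29.2 |

(readings scatter by 1 percentage point)

- as a solid, counted per litre of solution: Q
- at the start none of Q is in solution
- what has only dissolved of Q counts as not reacted
- the earlier runs do not show what temperature does; that part of a forecast is a guess

1. the best flask by amount of D, in percent of the Q charged; "all alike" if 1.5 percentage points covers them all (Saturday's / Monday's / Thursday's / Sunday's / all alike)
2. amount of D at the end, in percent of the Q charged, Saturday's
3. amount of D at the end, in percent of the Q charged, Monday's
4. amount of D at the end, in percent of the Q charged, Thursday's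
5. amount of D at the end, in percent of the Q charged, Sunday's

Between 20.0 s and 90.0 s the oak run lost Q from 78.4% to 29.2%, a straight fall of 0.422 min⁻¹ as a fraction of its charge, which I read as a rate of zero order, with its scatter. Saturday's charge is half the oak charge, so I expected the same moles per minute to take twice the fraction, and the lifetime of the solid, the time a charge lasts at that steady rate, came to 1.19 min.

I turned the settings by hand, one after the other. Time first: Saturday's 8.0 min is 6.72 lifetimes, so I expected the end of the run to add little. The charge next: over the same stretch D rose from 1.7% to 10.2%, a share of 17.3% of the Q lost, a reading with its scatter, and in my own reckoning, which is not the forecast's, I carried that share over to Saturday's. Temperature last: the oak run shows nothing of it, so I could only guess that Thursday's, the coldest, stretches the lifetime.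

The forecast, a little below my share, gave 16% for Saturday's, 16% for Monday's, 11% for Thursday's and 16% for Sunday's, and chose Saturday's: “The top three can't be separated, so I pick the measured temperature.”

The flasks gave 23.5%, 15.6%, 7.57% and 32.6% in that order, and the best was Sunday's.

    J → D (k = 0.670 min⁻¹, Ea = 97.0 kJ mol⁻¹)
    2 J → G (k = 21.0 L mol⁻¹ min⁻¹, Ea = 64.0 kJ mol⁻¹)
    Q ⇌ J, rate k3*(cs3 - [J]) while solid is left; crystals form when [J] > cs3 (solubility = 0.0630 M, k = 3.00 min⁻¹)
    J + D → E (k = 16.0 L mol⁻¹ min⁻¹, Ea = 76.0 kJ mol⁻¹)
    2 J → L (k = 0.00240 L mol⁻¹ min⁻¹, Ea = 69.0 kJ mol⁻¹)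
    (constants at 80 °C)

In Sunday's, at 0.357 min, J was used by passing into D 1.1 times as fast as by passing into G, and that flask ended with 32.6% of D, more than Saturday's 23.5%. Saturday's lifetime of 1.19 min lay inside 4.00 min, at which time that flask held J 0.689%, solid Q 0% and D 23.3%. At a fixed rate of loss the lifetime goes with the charge, so I reckon the neighbour of Sunday's with 60.0% of its charge at that fraction of Sunday's lifetime, and it held 40.7% of D against Sunday's 32.6%.

The earlier runs and the new flask are calculated for substances that don't exist; the scatter is artificial.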